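**Retrosynthetic overview**

1. Butanolide numbering: O1, C2 (lactone C=O), C3 (CH3), C4 (CO2H), C5 (14-oxopentadecyl). The C5 oxygen is β to the carboxyl carbon on C4 and γ to the C2 carbonyl. The O–C5–C4–CO2H unit is therefore first closed as a cis-oxetan-2-one (a four-membered ring absent from the target), and the same oxygen is later re-acylated by the C2 carboxyl to give the five-membered lactone.
2. The oxetanone is cut across C4–C5 and the O–acyl bond (catalytic asymmetric ketene–aldehyde [2+2]) into 15-oxohexadecanal and the ketene from the mono-acid chloride of benzyl (S)-2-methylsuccinate.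
3. The keto-aldehyde comes from ω-pentadecalactone (Weinreb amide, MeMgBr, oxidation). The acid chloride comes from an oxazolidinone-directed alkylation of a propionimide with tert-butyl bromoacetate, which sets C3.
4. Ring order: the four-membered lactone is closed first and joins the two fragments, hydroxide opens it, and the five-membered lactone is closed last.

Key step: step 8

Assumption: O-trimethylsilylquinine is taken as the pseudoenantiomer that gives the (3R,4S) cis-oxetanone (the quinidine-derived silyl ether giving the mirror image), as expected for simple alkylketenes. A model run of aldehyde 4 with propionyl chloride should confirm this sense before acid chloride 11 is committed.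

**Route**

Step 1
Reactants: 1 ω-pentadecalactone (oxacyclohexadecan-2-one)
Product: 2 15-hydroxy-N-methoxy-N-methylpentadecanamide
Conditions: MeNH(OMe)·HCl (3 equiv), AlMe3 (3 equiv), CH2Cl2, 0 °C to rt; aq. HCl work-up
Reagents that add atoms: N,O-dimethylhydroxylamine hydrochloride, CNOC.Cl
Why: Weinreb aminolysis of a lactone, in which the aluminium amide formed from AlMe3 and the amine salt opens the macrolactone at the acyl carbon and frees the terminal alcohol.

Step 2
Reactants: 2 15-hydroxy-N-methoxy-N-methylpentadecanamide
Product: 3 16-hydroxyhexadecan-2-one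
Conditions: MeMgBr (3.5 equiv), THF, 0 °C; aq. NH4Cl
Reagents that add atoms: methylmagnesium bromide, C[Mg]Br
Why: Weinreb ketone synthesis, in which the first equivalent of Grignard reagent deprotonates the alcohol and the amide takes up one methyl group only, because collapse to the ketone waits for the aqueous quench.

Step 3
Reactants: 3 16-hydroxyhexadecan-2-one
Product: 4 15-oxohexadecanal
Conditions: TEMPO (10 mol%), PhI(OAc)2 (1.1 equiv), CH2Cl2, rt; short silica plug, used the same day
Reagents that add atoms: none
Why: Oxoammonium-mediated (TEMPO/PhI(OAc)2) oxidation of a primary alcohol should stop at the aldehyde in anhydrous CH2Cl2 and leave the methyl ketone untouched.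

Step 4
Reactants: 5 (R)-4-benzyl-3-propionyloxazolidin-2-one; 6 tert-butyl bromoacetate
Product: 8 tert-butyl (S)-4-[(R)-4-benzyl-2-oxooxazolidin-3-yl]-3-methyl-4-oxobutanoate, via sodium Z-enolate 7 (not isolated)
Conditions: NaN(SiMe3)2 (1.1 equiv), THF, −78 °C; then 6 (2 equiv), −78 to −50 °C; aq. NH4Cl
Reagents that add atoms: none
Why: Evans alkylation, in which the chelated sodium Z-enolate is attacked by the bromoacetate on the face opposite the benzyl group of the (R)-auxiliary, which should set the methyl-bearing centre as (S).

Step 5
Reactants: 8 tert-butyl (S)-4-[(R)-4-benzyl-2-oxooxazolidin-3-yl]-3-methyl-4-oxobutanoate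
Product: 9 1-benzyl 4-tert-butyl (S)-2-methylsuccinate
Conditions: BnOH (2 equiv), n-BuLi (1.5 equiv), THF, −78 to 0 °C; then 8, 0 °C; aq. NH4Cl
Reagents that add atoms: benzyl alcohol (as lithium benzyloxide), OCc1ccccc1
Why: Transesterification of the N-acyloxazolidinone with lithium benzyloxide, which should attack the exocyclic imide carbonyl selectively, spare the tert-butyl ester and leave the α-centre unepimerised at 0 °C.

Step 6
Reactants: 9 1-benzyl 4-tert-butyl (S)-2-methylsuccinate
Product: 10 (S)-4-(benzyloxy)-3-methyl-4-oxobutanoic acid
Conditions: CF3CO2H/CH2Cl2 (1:3), 0 °C to rt; co-evaporation with toluene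
Reagents that add atoms: none
Why: Acidolysis of the tert-butyl ester through the tert-butyl cation (loss of 2-methylpropene) leaves the benzyl ester and the stereocentre untouched.

Step 7
Reactants: 10 (S)-4-(benzyloxy)-3-methyl-4-oxobutanoic acid
Product: 11 benzyl (S)-4-chloro-2-methyl-4-oxobutanoate
Conditions: (COCl)2 (1.3 equiv), DMF (cat.), CH2Cl2, 0 °C to rt; volatiles removed below 25 °C, used crude as a CH2Cl2 solution
Reagents that add atoms: oxalyl chloride, O=C(Cl)C(=O)Cl
Why: Acid chloride formation through the Vilsmeier-type chloroiminium species under neutral, cold conditions, which should avoid both epimerisation of the remote α-ester centre and thermal closure to the anhydride.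

Step 8
Reactants: 4 15-oxohexadecanal; 11 benzyl (S)-4-chloro-2-methyl-4-oxobutanoate
Product: 13 benzyl (S)-2-[(3R,4S)-2-oxo-4-(14-oxopentadecyl)oxetan-3-yl]propanoate, via ketene 12 (not isolated)
Conditions: O-trimethylsilylquinine (10 mol%), LiClO4 (2 equiv), iPr2NEt (2.5 equiv), CH2Cl2/Et2O, −78 °C; 11 (2 equiv) added over 3–4 h by syringe pump
Reagents that add atoms: none
Why: iPr2NEt dehydrochlorinates 11 to the monosubstituted ketene 12, and the quinuclidine nitrogen of the alkaloid adds to its carbonyl carbon to give a catalyst-bound acylammonium enolate, Z because the single ketene substituent turns away from the ammonium group; LiClO4 then ties the enolate oxygen and the aldehyde of 4 into a chair-like six-membered aldol transition state that forms the oxetanone C3–C4 bond (C4–C5 of the target). The lithium alkoxide so formed attacks the acylammonium carbon in a 4-exo-trig closure that makes the O–acyl bond, closes the oxetan-2-one and releases the catalyst. The closest known reaction is the cinchona alkaloid/lithium salt catalysed acyl halide–aldehyde cyclocondensation (formal ketene–aldehyde [2+2]) of alkyl-substituted acid chlorides with unbranched aliphatic aldehydes, applied here to a β-branched, ester-bearing member of that class. The Z enolate in the closed transition state should fix the cis relation of the two new centres, and the quinine scaffold, which shields one enolate face, should fix their absolute sense as (3R,4S) under catalyst control, regardless of the resident (S) centre in the ketene side chain. The step also needs the aldehyde to react in preference to the methyl ketone of 4, which the far lower electrophilicity of an unactivated ketone at −78 °C should secure, while the benzyl ester is a spectator and slow addition of 11 keeps the ketene concentration low enough to suppress dimerisation.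

Step 9
Reactants: 13 benzyl (S)-2-[(3R,4S)-2-oxo-4-(14-oxopentadecyl)oxetan-3-yl]propanoate
Product: 15 (2S,3R,4S)-4-methyl-5-oxo-2-(14-oxopentadecyl)tetrahydrofuran-3-carboxylic acid, via hydroxy diacid 14 (not isolated)
Conditions: LiOH·H2O (4 equiv), THF/H2O (3:1), 0 °C; then 2 M HCl to pH 1, rt to 40 °C
Reagents that add atoms: lithium hydroxide, [Li+].[OH-]
Why: Hydroxide should open the strained oxetanone at the acyl carbon (retention at the carbinol) and saponify the benzyl ester to give 14 as its dilithium salt, and on acidification the hydroxyl closes onto the C2 carboxyl in a 5-exo-trig lactonisation (the only unstrained ring available) without breaking a bond at any stereocentre, so the cis-oxetanone maps onto the 4,5-trans, 3,4-cis butanolide.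

**Compound list**

1 | ω-pentadecalactone (oxacyclohexadecan-2-one) | O=C1CCCCCCCCCCCCCCO1 | starting material
2 | 15-hydroxy-N-methoxy-N-methylpentadecanamide | CON(C)C(=O)CCCCCCCCCCCCCCO | intermediate
3 | 16-hydroxyhexadecan-2-one | CC(=O)CCCCCCCCCCCCCCO | intermediate
4 | 15-oxohexadecanal | CC(=O)CCCCCCCCCCCCCC=O | intermediate
5 | (R)-4-benzyl-3-propionyloxazolidin-2-one | CCC(=O)N1[C@H](Cc2ccccc2)COC1=O | starting material
6 | tert-butyl bromoacetate | CC(C)(C)OC(=O)CBr | starting material
7 | sodium Z-enolate of 5 (formed in the flask) | C/C=C(\[O-])N1[C@H](Cc2ccccc2)COC1=O.[Na+] | intermediate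
8 | tert-butyl (S)-4-[(R)-4-benzyl-2-oxooxazolidin-3-yl]-3-methyl-4-oxobutanoate | CC(C)(C)OC(=O)C[C@H](C)C(=O)N1[C@H](Cc2ccccc2)COC1=O | intermediate
9 | 1-benzyl 4-tert-butyl (S)-2-methylsuccinate | CC(C)(C)OC(=O)C[C@H](C)C(=O)OCc1ccccc1 | intermediate
10 | (S)-4-(benzyloxy)-3-methyl-4-oxobutanoic acid | OC(=O)C[C@H](C)C(=O)OCc1ccccc1 | intermediate
11 | benzyl (S)-4-chloro-2-methyl-4-oxobutanoate | ClC(=O)C[C@H](C)C(=O)OCc1ccccc1 | intermediate
12 | benzyl (S)-2-methyl-4-oxobut-3-enoate (the ketene from 11; formed in the flask) | O=C=C[C@H](C)C(=O)OCc1ccccc1 | intermediate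
13 | benzyl (S)-2-[(3R,4S)-2-oxo-4-(14-oxopentadecyl)oxetan-3-yl]propanoate | CC(=O)CCCCCCCCCCCCC[C@@H]1OC(=O)[C@@H]1[C@H](C)C(=O)OCc1ccccc1 | intermediate
14 | (2R,3S)-2-[(S)-1-hydroxy-15-oxohexadecyl]-3-methylsuccinic acid (formed in the flask; its dilithium salt until acidified) | CC(=O)CCCCCCCCCCCCC[C@H](O)[C@H](C(=O)O)[C@H](C)C(=O)O | intermediate
15 | (2S,3R,4S)-4-methyl-5-oxo-2-(14-oxopentadecyl)tetrahydrofuran-3-carboxylic acid | CC(=O)CCCCCCCCCCCCC[C@@H]1OC(=O)[C@@H](C)[C@H]1C(=O)O | target

**Step count**

Total: 9 steps. Longest linear sequence: 6 steps (steps 4 to 9, from 5 to 15).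

**Steps most likely to fail, with fallbacks**

Step 8. With the bulkier β-branched ketene, aldol addition of the catalyst-bound enolate may be outrun by ketene dimerisation, or the resident (S) centre may erode the facial selectivity of the alkaloid in a mismatched pairing. The fallback sets out from 11 and comes back at 14. (R)-4-Benzyloxazolidin-2-one (recovered from step 5) is lithiated (n-BuLi, THF, −78 °C) and acylated with 11 to give benzyl (S)-4-[(R)-4-benzyl-2-oxooxazolidin-3-yl]-2-methyl-4-oxobutanoate F1. An Evans syn-aldol (n-Bu2BOTf, iPr2NEt, CH2Cl2, 0 °C; then 4 at −78 °C; buffered H2O2 work-up at 0 °C) through the Z boron enolate in a chair transition state should give benzyl (2S,3R,4S)-3-[(R)-4-benzyl-2-oxooxazolidine-3-carbonyl]-4-hydroxy-2-methyl-18-oxononadecanoate F2, with the (R)-auxiliary setting the same two centres as the oxetanone would carry. LiOH/H2O2 (THF/H2O, 0 °C) then removes the auxiliary and the excess LiOH the benzyl ester, which arrives at 14; acidification as in step 9 closes it to 15.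

Step 9. While the benzyl ester is being saponified, base-mediated epimerisation at the carbon α to an ester or lactone carbonyl, or β-elimination of the opened hydroxy acid, may compete. The fallback sets out from 13 and comes back at 14. Hydrogenolysis (H2, Pd/C, EtOAc, rt), which the oxetanone and the ketone should tolerate, gives (S)-2-[(3R,4S)-2-oxo-4-(14-oxopentadecyl)oxetan-3-yl]propanoic acid F3. A brief exposure to LiOH (2.2 equiv, THF/H2O, 0 °C) then has only the strained ring to open and leads to 14 with no ester α-proton left in the molecule; acidification gives 15.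

Step 5. The alkoxide may attack the ring carbonyl of the oxazolidinone (endocyclic cleavage) or epimerise the α-methyl centre before acyl transfer is complete. The fallback sets out from 8 and comes back at 9. LiOH/H2O2 (THF/H2O, 0 °C) cleaves the auxiliary to (S)-4-(tert-butoxy)-2-methyl-4-oxobutanoic acid F4, and O-alkylation of its caesium carboxylate (BnBr, Cs2CO3, DMF, rt) gives 9.

**Further compounds**

F1 | step 8 | benzyl (S)-4-[(R)-4-benzyl-2-oxooxazolidin-3-yl]-2-methyl-4-oxobutanoate | O=C(C[C@H](C)C(=O)OCc1ccccc1)N1[C@H](Cc2ccccc2)COC1=O
F2 | step 8 | benzyl (2S,3R,4S)-3-[(R)-4-benzyl-2-oxooxazolidine-3-carbonyl]-4-hydroxy-2-methyl-18-oxononadecanoate | CC(=O)CCCCCCCCCCCCC[C@H](O)[C@H](C(=O)N1[C@H](Cc2ccccc2)COC1=O)[C@H](C)C(=O)OCc1ccccc1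
F3 | step 9 | (S)-2-[(3R,4S)-2-oxo-4-(14-oxopentadecyl)oxetan-3-yl]propanoic acid | CC(=O)CCCCCCCCCCCCC[C@@H]1OC(=O)[C@@H]1[C@H](C)C(=O)O
F4 | step 5 | (S)-4-(tert-butoxy)-2-methyl-4-oxobutanoic acid | CC(C)(C)OC(=O)C[C@H](C)C(=O)O
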